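(The numbers in the tables are calculated on assumed constants; noise was put on by code.)

| flask | Z | X | remark | time |
|---|---|---|---|---|
| theta | 0.013 M | 0.040 M | run made earlier |  |
| beta | 0.010 M | 0.040 M | run made earlier |  |
| midnight | 0.020 M | 0.0400 M |  | 25 h |
| dusk | 0.020 M | 0.0600 M |  | 25 h |
- theta (time / h: L / %, D / %): 0.250: 1.0, 0; 0.833: 3.2, 0; 1.33: 5.2, 0; 2.00: 7.6, 0; 3.00: 11.0, 0.4; 4.00: 14.1, 0.8; 5.00: 16.3, 0
- beta (time / h: L / %, D / %): 0.667: 3.2, 0.5; 1.33: 5.6, 0.3; 2.00: 7.2, 0; 3.00: 11.3, 0.1; 4.00: 13.9, 0.6; 5.00: 16.0, 0

(standard deviation of a reading: 0.3 percentage points)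
- which of these holds the largest part of the Z at the end of midnight (D / L / Z)
- which of these holds the largest part of the Z at the end of dusk (D / L / Z)
- how much L is there at the end of midnight, in percent of the Z charged
- a reading or a percentage of D counts all its forms, free or not

1. The easy step came first. I turned theta's last L reading into an exposure E, the logarithm of Z charged over Z left, which gave 0.178 at 5.00 h. Divided by the X charged, this is a = 4.45 /M, the exposure per charged X.

2. Z charge: by hand, a loss first order in Z (pseudo-first-order) leaves a unmoved. Beta gave 4.36 /M, so I carried a to midnight's larger Z, though that is an extrapolation.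

3. Time: by hand, E grows steadily. But theta's E per hour fell from 0.0395 /h to 0.0307 /h, while making L had used 5.30% of the X. I assumed this fall ran on towards zero, with a roughly read half-life of 8.23 h. On that assumption I put midnight's E at 0.448, which leaves Z at 63.9%.

4. X charge: by hand and untested, E scales with X. I put dusk's E at 1.50 times midnight's, which leaves Z at 51.0%, a near tie that I gave to Z.

The forecast named L at midnight and L at dusk, with n at 51%; of the sag it said that it “may hint at inhibition”, and it shaded its L down to that n. My midnight answer differed: Z, with L and D sharing 36.1%.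

Midnight gave Z: Z 57.0%, L 39.1%. Dusk gave L: L 49.8%, Z 42.6%.

    Z + D ⇌ G, settled at all times (K = 19.0 /M)
    X ⇌ J (K = 1.28, k = 2.48 × 10⁻⁵ /s)
    Z + X → L (k = 3.15 × 10⁻⁴ /M/s)
    X + L → D (k = 8.49 × 10⁻⁵ /M/s)

Midnight's Z stood below my reckoning, and its X stood at 33% of its charge at 25.0 h. Its exposure per charged X was 3.16 times a. I applied that factor to the neighbouring flask, midnight with 0.068 M of X: E = 0.954, so Z left is 38.5%. That flask held Z at 37.8%, and its largest share was L, at 52.8%.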